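Late in a run the question is how much product stands at 80 s, when two portions of starting material have met an equal charge of protic impurity.

    starting material + 2 product → 3 product (k1 = 4890 /M²/s)
    starting material → product (k2 = 8.18 × 10⁻⁴ /s)
    starting material + protic impurity → quenched substrate (k3 = 18.9 /M/s)

in all of them: starting material 10 mM (in portions, 2); protic impurity 10.0 mM; time 80 s

| charge | remark |
|---|---|
| south | the portions of starting material follow each other after 1.2 s, the first at the start |
| east | the portions of starting material follow each other after 3.0 s, the first at the start |
| south-east | the portions of starting material follow each other after 10 s, the first at the start |
| north-east | the portions of starting material follow each other after 30 s, the first at the start |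

1. [product] at the end for south, east, south-east, north-east, in this order
2. how the row runs (falls all the way / rises, then falls / hardly changes / falls, then rises / rises all the way)

- a step written with two of one species runs at k times the square of its concentration and takes two of it each time
- "hardly changes" means that all values lie within two and a half points (for a concentration: within two and a half percent of the largest)
- run time (south): 80 s

I wrote A, P and H for the concentrations of starting material, product and protic impurity, and kd, ka and kq for the constants of the direct conversion, the autocatalytic step and the quench. Dividing the rate of product formation by the rate of impurity loss removed both A and time: dP/dH = −(kd + ka·P²)/(kq·H). Without the autocatalytic term this integrates to P = s·ln(Hc/H), where Hc is the impurity charged and s = kd/kq = 0.0433 mM, the crossover concentration, is the impurity level at which quench and conversion use starting material equally. H/s is thus the selectivity factor of quench over conversion.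

It starts at 231, so I set A equal to H and treated the charge as added at once, which gave H = Hc/(1 + kq·Hc·t), or 6.20% of the charge at 80 s. That made P 0.120 mM. The autocatalytic term matches kd at P = 0.409 mM, so I dropped it. My reckoning gave one number, not a row. The quench time 1/(kq·Hc) is 5.29 s, so I expected south, at 1.2 s, to read like a single charge, and north-east, at 30 s, to stand lowest.

The forecast gave 0.121 mM, 0.12 mM, 0.117 mM and 0.106 mM, a row that falls all the way, since “later second portions leave less time”.

The simulation gave 0.120 mM, 0.119 mM, 0.117 mM and 0.105 mM, a row that falls all the way.

At 80.0 s in south, the quench was still using starting material 16 times as fast as the conversion, and the 0.676 mM of impurity left, divided by s, gives 15.6. With 6.8% of the impurity left in south, s·ln(Hc/H) gives 0.116 mM against 0.120 mM found, and, with 9.2% of the impurity left in north-east, 0.103 mM against 0.105 mM found.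

The constants used here stand for no real mixture; the result is computed.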